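**Plan**

1. Germacrane locants are used (ring C1–C10, C14 on C10, C15 on C4, C11–C13 on C7; lactone O on C6, acetates on C8 and C13). Retrosynthesis: both oxiranes go back to the E,E-1(10),4-diene; the lactone C12–O6 bond is opened to a Z-enoate with silylated C6–OH; the ten-membered carbocycle is cut at C3–C4; the chain is cut at C2–C3, C8–C9, C7–C8, C11–C13 and C6–C7.
2. Enabling feature: C4 is the methyl-bearing carbon of the 4,5-oxirane, a latent E-trisubstituted alkene, so it can be an alkenyl iodide. C3 is the second carbon beyond C1 of the 1,10-oxirane (latent alkene), so a terminal diene C10=C1–C2=C3 gives a primary C3 borane. An intramolecular B-alkyl Suzuki–Miyaura coupling then closes the carbocycle.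
3. Forward: the chain first: (E)-3-iodobut-2-enal (C4–C6, C15) plus methyl propiolate (C7, C11, C12); vinyl (C8) and formaldehyde (C13) added across the alkyne; C8 aldehyde plus prenal dienolate (C9, C10, C14, C1, C2); methylene (C3). Then the ten-membered ring, then the butenolide ring, last both oxirane rings.
4. Stereochemistry: C6 by catalyst-controlled alkynylation; C8 by a chiral-Lewis-acid-controlled vinylogous aldol; Z-C7=C11 by syn-carbocupration; E-C4=C5 from the iodoalkene; E-C1=C10 from the vinylogous aldol; C1, C10, C4, C5 by outer-face epoxidation of the macrocycle.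

Key step: step 12

Remark: in steps 3 and 9 the named antipode of the ligand or promoter is the one assumed to deliver the required aldehyde face; if the facial sense is opposite for these substrates, the other antipode is used and nothing else changes.

**Route**

Step 1
Reactants: 1 but-2-yn-1-ol
Product: 3 (E)-3-iodobut-2-en-1-ol, via alkenylzirconocene 2 (not isolated)
Conditions: i-Bu2AlH (1.0 equiv), THF, 0 °C; Cp2ZrCl2/i-Bu2AlH (1.2 equiv each, forms Cp2Zr(H)Cl), 0 °C to rt; I2, −78 to 0 °C
Reagents that add atoms: iodine, II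
Why: syn-hydrozirconation of the propargylic aluminium alkoxide should place zirconium on the carbon remote from oxygen, and iodinolysis of the C–Zr bond with retention should give the E iodoalkene (hydrozirconation–iodination).

Step 2
Reactants: 3 (E)-3-iodobut-2-en-1-ol
Product: 4 (E)-3-iodobut-2-enal
Conditions: MnO2 (activated, excess), CH2Cl2, rt
Reagents that add atoms: none
Why: MnO2 oxidizes allylic alcohols under neutral conditions, so the E iodoalkene should survive unchanged (allylic oxidation).

Step 3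
Reactants: 4 (E)-3-iodobut-2-enal; 5 methyl propiolate
Product: 6 methyl (4R,5E)-4-hydroxy-6-iodohept-5-en-2-ynoate
Conditions: (S,S)-ProPhenol (20 mol %), Me2Zn (3 equiv), Ph3PO (40 mol %), toluene, 0 °C
Reagents that add atoms: none
Why: the dinuclear zinc–ProPhenol complex should deliver the zinc alkynylide of the propiolate to one face of the enal (catalytic asymmetric alkynylation), which sets the carbinol carbon (later C6) by catalyst control.

Step 4
Reactants: 6 methyl (4R,5E)-4-hydroxy-6-iodohept-5-en-2-ynoate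
Product: 7 methyl (4R,5E)-4-[(tert-butyldimethylsilyl)oxy]-6-iodohept-5-en-2-ynoate
Conditions: TBSOTf, 2,6-lutidine, CH2Cl2, −78 °C
Reagents that add atoms: tert-butyldimethylsilyl triflate, CC(C)(C)[Si](C)(C)OS(=O)(=O)C(F)(F)F
Why: silyl ether formation with a hindered base spares the base-sensitive γ-hydroxy ynoate and blocks lactonization, so C6–H stays non-acidic until the ring is closed.

Step 5
Reactants: 7 methyl (4R,5E)-4-[(tert-butyldimethylsilyl)oxy]-6-iodohept-5-en-2-ynoate
Product: 9 methyl (2Z,4R,5E)-4-[(tert-butyldimethylsilyl)oxy]-3-ethenyl-2-(hydroxymethyl)-6-iodohepta-2,5-dienoate, via α-cuprio dienoate 8 (not isolated)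
Conditions: (CH2=CH)2CuMgBr [from CH2=CHMgBr (2.2 equiv) and CuI (1.1 equiv)], THF, −78 °C; Et2AlCl, then CH2O (monomeric, THF), −78 to −40 °C; aq NH4Cl
Reagents that add atoms: vinylmagnesium bromide, C=C[Mg]Br; formaldehyde, C=O
Why: syn-carbocupration of the 2-alkynoate puts vinyl on the β-carbon (C7), and the α-alkenylcopper should be trapped by formaldehyde at C11 with retention (tandem conjugate addition–aldol), so the ester ends up cis to C6 on the tetrasubstituted alkene.

Step 6
Reactants: 9 methyl (2Z,4R,5E)-4-[(tert-butyldimethylsilyl)oxy]-3-ethenyl-2-(hydroxymethyl)-6-iodohepta-2,5-dienoate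
Product: 10 methyl (2Z,4R,5E)-2-(acetoxymethyl)-4-[(tert-butyldimethylsilyl)oxy]-3-ethenyl-6-iodohepta-2,5-dienoate
Conditions: Ac2O, pyridine, DMAP (cat.), CH2Cl2, 0 °C
Reagents that add atoms: acetic anhydride, CC(=O)OC(C)=O
Why: acylation of the primary allylic alcohol installs the C13 acetate of the target and prevents hemiacetal formation with the aldehyde made next.

Step 7
Reactants: 10 methyl (2Z,4R,5E)-2-(acetoxymethyl)-4-[(tert-butyldimethylsilyl)oxy]-3-ethenyl-6-iodohepta-2,5-dienoate
Product: 12 methyl (2E,4R,5E)-2-(acetoxymethyl)-4-[(tert-butyldimethylsilyl)oxy]-3-formyl-6-iodohepta-2,5-dienoate, via vicinal diol 11 (not isolated)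
Conditions: OsO4 (2 mol %), NaIO4 (4 equiv), 2,6-lutidine, dioxane/H2O, rt
Reagents that add atoms: osmium tetroxide, O=[Os](=O)(=O)=O; sodium periodate, [Na+].[O-]I(=O)(=O)=O
Why: the terminal alkene of the dienoate should be dihydroxylated much faster than the iodinated trisubstituted and the electron-poor tetrasubstituted alkenes, and periodate cleaves the diol in the same flask (Lemieux–Johnson oxidation).

Step 8
Reactants: 13 3-methylbut-2-enal
Product: 14 (E)-tert-butyldimethyl[(3-methylbuta-1,3-dien-1-yl)oxy]silane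
Conditions: TBSOTf, Et3N, Et2O, 0 °C to rt
Reagents that add atoms: tert-butyldimethylsilyl triflate, CC(C)(C)[Si](C)(C)OS(=O)(=O)C(F)(F)F
Why: O-silylation of the enal followed by γ-deprotonation should give the (1E)-silyl dienol ether (silyl dienolate formation).

Step 9
Reactants: 12 methyl (2E,4R,5E)-2-(acetoxymethyl)-4-[(tert-butyldimethylsilyl)oxy]-3-formyl-6-iodohepta-2,5-dienoate; 14 (E)-tert-butyldimethyl[(3-methylbuta-1,3-dien-1-yl)oxy]silane
Product: 15 methyl (2Z,4S,6E)-2-(acetoxymethyl)-4-hydroxy-3-[(1R,2E)-1-[(tert-butyldimethylsilyl)oxy]-3-iodobut-2-en-1-yl]-6-methyl-8-oxoocta-2,6-dienoate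
Conditions: B-phenyl oxazaborolidinone from N-tosyl-D-tryptophan and PhBCl2 (1.0 equiv), i-PrOH (1.1 equiv), EtCN, −78 °C
Reagents that add atoms: none
Why: the aldehyde-derived dienolate should attack through its γ-carbon to give the E enal while the chiral boron Lewis acid shields one aldehyde face (vinylogous Mukaiyama aldol reaction), which sets C8 as S by reagent control.

Step 10
Reactants: 15 methyl (2Z,4S,6E)-2-(acetoxymethyl)-4-hydroxy-3-[(1R,2E)-1-[(tert-butyldimethylsilyl)oxy]-3-iodobut-2-en-1-yl]-6-methyl-8-oxoocta-2,6-dienoate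
Product: 16 methyl (2Z,4S,6E)-2-(acetoxymethyl)-4-hydroxy-3-[(1R,2E)-1-[(tert-butyldimethylsilyl)oxy]-3-iodobut-2-en-1-yl]-6-methylnona-2,6,8-trienoate
Conditions: Ph3PCH3Br (3 equiv), KN(SiMe3)2 (2.9 equiv), THF, −78 to 0 °C
Reagents that add atoms: methyltriphenylphosphonium bromide, C[P+](c1ccccc1)(c1ccccc1)c1ccccc1.[Br-]
Why: the unhindered enal should react with Ph3P=CH2 at low temperature far faster than the esters (Wittig methylenation), giving the terminal E-diene C10=C1–C2=C3.

Step 11
Reactants: 16 methyl (2Z,4S,6E)-2-(acetoxymethyl)-4-hydroxy-3-[(1R,2E)-1-[(tert-butyldimethylsilyl)oxy]-3-iodobut-2-en-1-yl]-6-methylnona-2,6,8-trienoate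
Product: 17 methyl (2Z,4S,6E)-4-acetoxy-2-(acetoxymethyl)-3-[(1R,2E)-1-[(tert-butyldimethylsilyl)oxy]-3-iodobut-2-en-1-yl]-6-methylnona-2,6,8-trienoate
Conditions: Ac2O, pyridine, DMAP (cat.), CH2Cl2, 0 °C
Reagents that add atoms: acetic anhydride, CC(=O)OC(C)=O
Why: acylation of the secondary allylic alcohol installs the C8 acetate with retention, since the C–O bond is not touched.

Step 12
Reactants: 17 methyl (2Z,4S,6E)-4-acetoxy-2-(acetoxymethyl)-3-[(1R,2E)-1-[(tert-butyldimethylsilyl)oxy]-3-iodobut-2-en-1-yl]-6-methylnona-2,6,8-trienoate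
Product: 19 methyl (2Z)-3-acetoxy-2-[(2S,4E,8E,10R)-2-acetoxy-10-[(tert-butyldimethylsilyl)oxy]-4,8-dimethylcyclodeca-4,8-dien-1-ylidene]propanoate, via B-alkyl-9-BBN borane 18 (not isolated)
Conditions: 9-BBN (1.5 equiv), THF, 0 °C to rt; then syringe-pump addition to Pd(dppf)Cl2 (20 mol %), AsPh3 (20 mol %), Cs2CO3 (3 equiv), DMF/THF/H2O, rt, final 1 mM
Reagents that add atoms: none
Why: 9-BBN should add anti-Markovnikov only to the terminal C2=C3 alkene of the 1,3-diene (the trisubstituted, iodinated and tetrasubstituted alkenes are too hindered) to give the primary C3 borane 18; zerovalent palladium then inserts into the C4–I bond with retention, the base-activated borate transfers the primary alkyl group to palladium, and reductive elimination forms the C3(sp3)–C4(sp2) bond. The closest known reaction type is the intramolecular B-alkyl Suzuki–Miyaura coupling used to close macrocyclic alkenes. The only ring closed is the ten-membered carbocycle, by end-to-end macrocyclization in which both coupling carbons and the C4=C5 alkene become endocyclic (an eleven-membered palladacycle contracts on reductive elimination). No new stereocentre is formed; what the step fixes is the E geometry of C4=C5 (from the iodoalkene) beside the untouched E-C1=C10, and these two alkenes later become C4, C5, C1 and C10. The step needs ring closure to outrun oligomerization, β-hydride elimination and ionization of the allylic acetates: slow addition at high dilution, the Z-tetrasubstituted C7=C11 alkene that carries C6 and C8 on one carbon as a turn, and fast reductive elimination from the dppf complex should secure this, while the acyclic C6 silyl ether keeps C6–H non-acidic toward Cs2CO3.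

Step 13
Reactants: 19 methyl (2Z)-3-acetoxy-2-[(2S,4E,8E,10R)-2-acetoxy-10-[(tert-butyldimethylsilyl)oxy]-4,8-dimethylcyclodeca-4,8-dien-1-ylidene]propanoate
Product: 21 (6R,8S)-8,13-diacetoxygermacra-1(10)E,4E,7(11)-trien-12,6-olide, via hydroxy ester 20 (not isolated)
Conditions: HF·pyridine, pyridine, THF, 0 °C to rt
Reagents that add atoms: none
Why: buffered fluoride cleaves the allylic silyl ether, and the freed C6 hydroxyl, held cis to the ester on the tetrasubstituted alkene, should close the butenolide spontaneously (desilylation–lactonization) without acid that would trigger transannular cyclization of the cyclodecadiene.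

Step 14
Reactants: 21 (6R,8S)-8,13-diacetoxygermacra-1(10)E,4E,7(11)-trien-12,6-olide
Product: 22 (1R,4R,5R,6S,8S,10R)-8,13-diacetoxy-1,10:4,5-diepoxygermacr-7(11)-en-12,6-olide
Conditions: DMDO (3 equiv), acetone, −20 to 0 °C
Reagents that add atoms: dimethyldioxirane, CC1(C)OO1
Why: the neutral dioxirane should epoxidize the two electron-rich trisubstituted ring alkenes and leave the electron-poor butenolide alkene, and attack on the outer face of each alkene in the crown conformer (both ring methyls syn, as known for germacranolide 6α-olides) should give the 1β,10α- and 4α,5β-oxiranes (dioxirane epoxidation).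

**Compound list**

1 | but-2-yn-1-ol | CC#CCO | starting material
2 | (E)-alkenylzirconocene chloride of the diisobutylaluminium alkoxide of 1 (Zr on C3; not isolated) | C/C(=C\CO[Al](CC(C)C)CC(C)C)[Zr](Cl)(C1C=CC=C1)C1C=CC=C1 | intermediate
3 | (E)-3-iodobut-2-en-1-ol | C/C(I)=C\CO | intermediate
4 | (E)-3-iodobut-2-enal | C/C(I)=C\C=O | intermediate
5 | methyl propiolate | C#CC(=O)OC | starting material
6 | methyl (4R,5E)-4-hydroxy-6-iodohept-5-en-2-ynoate | COC(=O)C#C[C@H](O)/C=C(\C)I | intermediate
7 | methyl (4R,5E)-4-[(tert-butyldimethylsilyl)oxy]-6-iodohept-5-en-2-ynoate | COC(=O)C#C[C@H](O[Si](C)(C)C(C)(C)C)/C=C(\C)I | intermediate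
8 | α-cuprio dienoate (Cu on C11, vinyl on C7, syn; not isolated) | COC(=O)/C([Cu])=C(/C=C)[C@H](O[Si](C)(C)C(C)(C)C)/C=C(\C)I | intermediate
9 | methyl (2Z,4R,5E)-4-[(tert-butyldimethylsilyl)oxy]-3-ethenyl-2-(hydroxymethyl)-6-iodohepta-2,5-dienoate | COC(=O)/C(CO)=C(/C=C)[C@H](O[Si](C)(C)C(C)(C)C)/C=C(\C)I | intermediate
10 | methyl (2Z,4R,5E)-2-(acetoxymethyl)-4-[(tert-butyldimethylsilyl)oxy]-3-ethenyl-6-iodohepta-2,5-dienoate | COC(=O)/C(COC(C)=O)=C(/C=C)[C@H](O[Si](C)(C)C(C)(C)C)/C=C(\C)I | intermediate
11 | vicinal diol from the ethenyl group of 10 (both epimers at the new carbinol; not isolated) | COC(=O)/C(COC(C)=O)=C(/C(O)CO)[C@H](O[Si](C)(C)C(C)(C)C)/C=C(\C)I | intermediate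
12 | methyl (2E,4R,5E)-2-(acetoxymethyl)-4-[(tert-butyldimethylsilyl)oxy]-3-formyl-6-iodohepta-2,5-dienoate | COC(=O)/C(COC(C)=O)=C(/C=O)[C@H](O[Si](C)(C)C(C)(C)C)/C=C(\C)I | intermediate
13 | 3-methylbut-2-enal | CC(C)=CC=O | starting material
14 | (E)-tert-butyldimethyl[(3-methylbuta-1,3-dien-1-yl)oxy]silane | C=C(C)/C=C/O[Si](C)(C)C(C)(C)C | intermediate
15 | methyl (2Z,4S,6E)-2-(acetoxymethyl)-4-hydroxy-3-[(1R,2E)-1-[(tert-butyldimethylsilyl)oxy]-3-iodobut-2-en-1-yl]-6-methyl-8-oxoocta-2,6-dienoate (C8–OH, 8S) | COC(=O)/C(COC(C)=O)=C(/[C@@H](O)C/C(C)=C/C=O)[C@H](O[Si](C)(C)C(C)(C)C)/C=C(\C)I | intermediate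
16 | methyl (2Z,4S,6E)-2-(acetoxymethyl)-4-hydroxy-3-[(1R,2E)-1-[(tert-butyldimethylsilyl)oxy]-3-iodobut-2-en-1-yl]-6-methylnona-2,6,8-trienoate | COC(=O)/C(COC(C)=O)=C(/[C@@H](O)C/C(C)=C/C=C)[C@H](O[Si](C)(C)C(C)(C)C)/C=C(\C)I | intermediate
17 | methyl (2Z,4S,6E)-4-acetoxy-2-(acetoxymethyl)-3-[(1R,2E)-1-[(tert-butyldimethylsilyl)oxy]-3-iodobut-2-en-1-yl]-6-methylnona-2,6,8-trienoate | COC(=O)/C(COC(C)=O)=C(/[C@@H](OC(C)=O)C/C(C)=C/C=C)[C@H](O[Si](C)(C)C(C)(C)C)/C=C(\C)I | intermediate
18 | B-alkyl-9-BBN borane of 17 (boron on C3; not isolated) | COC(=O)/C(COC(C)=O)=C(/[C@@H](OC(C)=O)C/C(C)=C/CCB1C2CCCC1CCC2)[C@H](O[Si](C)(C)C(C)(C)C)/C=C(\C)I | intermediate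
19 | methyl (2Z)-3-acetoxy-2-[(2S,4E,8E,10R)-2-acetoxy-10-[(tert-butyldimethylsilyl)oxy]-4,8-dimethylcyclodeca-4,8-dien-1-ylidene]propanoate | COC(=O)/C(COC(C)=O)=C1/[C@@H](OC(C)=O)C/C(C)=C/CC/C(C)=C/[C@H]1O[Si](C)(C)C(C)(C)C | intermediate
20 | methyl (2E)-3-acetoxy-2-[(2S,4E,8E,10R)-2-acetoxy-10-hydroxy-4,8-dimethylcyclodeca-4,8-dien-1-ylidene]propanoate (not isolated) | COC(=O)/C(COC(C)=O)=C1/[C@@H](OC(C)=O)C/C(C)=C/CC/C(C)=C/[C@H]1O | intermediate
21 | (6R,8S)-8,13-diacetoxygermacra-1(10)E,4E,7(11)-trien-12,6-olide | CC(=O)OCC1=C2[C@@H](OC(C)=O)C/C(C)=C/CC/C(C)=C/[C@H]2OC1=O | intermediate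
22 | (1R,4R,5R,6S,8S,10R)-8,13-diacetoxy-1,10:4,5-diepoxygermacr-7(11)-en-12,6-olide | CC(=O)OCC1=C2[C@@H](OC(C)=O)C[C@@]3(C)O[C@@H]3CC[C@@]3(C)O[C@@H]3[C@H]2OC1=O | target

**Count and risks**

Total steps: 14. Longest linear sequence: 13 (steps 1–7 and 9–14; step 8 is a one-step branch).

Most likely to fail:

1. Step 12. Oligomerization, protodeboronation or β-hydride elimination may outrun closure of the strained ten-membered ring, and zerovalent palladium with aqueous base may ionize or hydrolyse the allylic acetates. The fallback sets out from 17 and returns at 19, and makes the same C3–C4 bond from an organozinc without base. Hydroboration of 17 as before, then NaBO3·4H2O, should give the C3 primary alcohol F1. I2, PPh3 and imidazole should give the C3 primary iodide F2. Zinc insertion (Zn dust, LiCl, THF, rt; the alkenyl iodide inserts far more slowly) should give the C3 alkylzinc iodide F3. Slow addition of F3 to Pd2(dba)3 and SPhos (zerovalent palladium) in THF/NMP at high dilution should close the ring by intramolecular Negishi coupling to 19.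

2. Step 5. The alkenylcopper may be protonated instead of trapped by formaldehyde, or the alkene geometry may be lost through the allenoate. The fallback sets out from 7 and returns at 9, and separates the two bond formations. Carbocupration as before followed by an I2 quench should give the α-iodo dienoate F4. i-PrMgCl·LiCl at −78 °C should exchange only the ester-activated iodide to give the α-chloromagnesio dienoate F5, which is more nucleophilic than the copper species and should add to CH2O to give 9.

3. Step 9. Facial selectivity may be poor if the chiral Lewis acid and the C6 stereocentre oppose each other, and α-attack of the dienolate may compete. The fallback sets out from 12 and returns at 17, and corrects C8 by inversion instead of reagent control. The aldol is run with whichever Lewis acid (for example B(C6F5)3) gives the cleanest single epimer; if that is the 8R hydroxy enal F6, it is methylenated as in step 10 to the 8R diene alcohol F7. Mitsunobu esterification of F7 with AcOH (PPh3, DIAD) should invert C8 and give 17 directly.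

Further compounds
F1 | step 12 | C3 primary alcohol from hydroboration–oxidation of 17 | COC(=O)/C(COC(C)=O)=C(/[C@@H](OC(C)=O)C/C(C)=C/CCO)[C@H](O[Si](C)(C)C(C)(C)C)/C=C(\C)I
F2 | step 12 | C3 primary iodide | COC(=O)/C(COC(C)=O)=C(/[C@@H](OC(C)=O)C/C(C)=C/CCI)[C@H](O[Si](C)(C)C(C)(C)C)/C=C(\C)I
F3 | step 12 | C3 alkylzinc iodide | COC(=O)/C(COC(C)=O)=C(/[C@@H](OC(C)=O)C/C(C)=C/CC[Zn]I)[C@H](O[Si](C)(C)C(C)(C)C)/C=C(\C)I
F4 | step 5 | methyl (2E,4R,5E)-4-[(tert-butyldimethylsilyl)oxy]-3-ethenyl-2,6-diiodohepta-2,5-dienoate | COC(=O)/C(I)=C(/C=C)[C@H](O[Si](C)(C)C(C)(C)C)/C=C(\C)I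
F5 | step 5 | α-chloromagnesio dienoate (Mg on C11) | COC(=O)/C([Mg]Cl)=C(/C=C)[C@H](O[Si](C)(C)C(C)(C)C)/C=C(\C)I
F6 | step 9 | 8R epimer of 15 | COC(=O)/C(COC(C)=O)=C(/[C@H](O)C/C(C)=C/C=O)[C@H](O[Si](C)(C)C(C)(C)C)/C=C(\C)I
F7 | step 9 | 8R epimer of 16 | COC(=O)/C(COC(C)=O)=C(/[C@H](O)C/C(C)=C/C=C)[C@H](O[Si](C)(C)C(C)(C)C)/C=C(\C)I
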